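**Remark on conventions.** Atoms carry elemane numbers: ring C10 (methyl C14, vinyl C1=C2), C9, C8, C7 (arm C11 with methylene C13 and carbonyl C12), C6, C5 (arm C4 with methylene C15 and C3). With the ring drawn so that C10→C9→C8→C7→C6→C5 runs clockwise, "upper" is the face toward the viewer. In the target C14, the C5 arm and O6 are upper; the vinyl group, O9, O8 and C11 are lower.

## The problem

Target 25 is a single cyclohexane in which all six ring carbons are stereogenic. C10 is quaternary, and a cis-fused α-methylene-γ-lactone (O8–C12(=O)–C11(=C13)–C7) spans C7 and C8. No chain has to be built; the task is to place six substituents on one ring with the correct relative and absolute configuration. The stereocentres can be relayed round the ring from one resident centre. C7 can set C6 (anti) and O6 can set C5 (syn, by delivery). C5 can set C10 (anti). C7 can also set C8, because a C12 carboxylate tethered to C7 can only close cis, and C8 can then set C9. Three unsaturated arms must be kept apart in oxidation level: the vinyl group stays untouched, C12 becomes a carboxyl, and C3 becomes an aldehyde. Several groups are fragile: the angelate isomerises Z to E, the methylene lactone and the 2-substituted acrolein (C15=C4–C3=O) are Michael acceptors, the acetate is base-labile, and C8 is epimerisable while C9 is a ketone. Strong base, nucleophiles and hydride must therefore be finished before the aldehyde and the angelate appear. The feature that opens the route is that C5 sits between oxygenated C6 and methyl-bearing C10, which is attached to oxygenated C9. This is a 4-hydroxy-2-methylcyclohex-2-enone (C9=O, C10=C5, C6–OH), in which O6 can steer a carbon nucleophile to C5 and the resulting C9–C10 enolate can accept the vinyl group. In addition, C7 with its three-carbon arm lies para to C10 and next-but-one to C9, which is the substitution pattern of carvone.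

## Retrosynthesis

**25 ⇒ 24 ⇒ 23.** No skeletal bond is cut; the C3 aldehyde is traced back through allylic alcohol 24 to the methyl of an isopropenyl group in 23. The enal is the most electrophilic and reduction-sensitive group, so it is made last. In 23 the C5 isopropenyl is the only electron-rich alkene with allylic hydrogens: the vinyl group has none, and the angelate and methylene lactone are electron-poor. The forward steps must oxidise one methyl group chemoselectively.

**23 ⇒ 20 + 21.** The O9–acyl bond is cut, removing angelic acid 21. Acylating any earlier would expose the Z-enoate to hydride, base and bromination. Alcohol 20 is five carbons simpler and has only one free hydroxyl. The forward reaction must acylate a hindered secondary alcohol without Z-to-E isomerisation.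

**20 ⇒ 19.** The C9–H bond is cut, leaving keto lactone 19. The ketone is kept this long because it activates C8 for the lactone closure and is the carbonyl of the key step. The forward reduction must deliver hydride to the upper face and spare the methylene lactone.

**19 ⇒ 18 ⇒ 15.** The O8–C8 bond is cut, not the acyl C12–O8 bond. An 8-hydroxyl cis to the C7 arm cannot be installed directly, because electrophiles enter C8 anti to that arm. Bromine entering anti, followed by displacement with inversion by the tethered C12 carboxylate, must give the cis lactone. Bromo acid 18 goes back to silyl ether 15 by adjusting the oxidation level of C12 (via alcohol 16 and aldehyde 17).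

**15 ⇒ 14 ⇒ 13 ⇒ 12.** The C8–Br bond is cut through silyl enol ether 14. The O6 acetate of 13, a group of the target, is installed on 12 and serves as the protecting group from then on. Ketone 12 has only one enolisable side, so regiochemistry is not an issue.

**12 ⇒ 7 + 8 + 9.** The C5–C4 and C10–C1 bonds are cut. This removes two of the three arms and two stereocentres at once and leaves γ-hydroxy enone 7, isopropenylmagnesium bromide 8 and vinyl bromide 9. Cutting either bond alone would need a separately prepared regiodefined enolate. Cutting both lets the conjugate addition generate the enolate that is then vinylated. The forward reaction needs 1,4-addition syn to O6 and C-vinylation at C10 anti to the new C5 group.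

**7 ⇒ 6 ⇒ 5.** The C6–O bond is cut. The hydroxyl is introduced by oxidising the linear dienol silyl ether 6 at its γ-terminus, anti to the adjacent C7 arm. Enone 5 lacks one stereocentre and one oxygen.

**5 ⇒ 4 ⇒ 3 ⇒ 2 ⇒ 1.** The C12–O bond is cut. The oxygen is placed on the isopropenyl methyl of (R)-(−)-carvone 1 by allylic chlorination (2), acetate displacement (3), methanolysis (4) and silylation (5). Carvone supplies all six ring carbons, C14, C11–C13 and the C7 stereocentre.

## Roads not taken

**Alternative 1:** This road cuts C7–C11 and C8–C12 and takes both lactone carbons from allene A2. The substrate is the C9 enone A1, which has a C7=C8 double bond, a silyl ether at O6, the C5 arm as a ketal and the vinyl group as a silyloxyethyl chain. In the forward step the enone triplet adds A2 head-to-head to give the cis-fused methylenecyclobutane A3, anti to the C6 silyloxy group. Its strength is that the cis relation of C7 and C8 is enforced by the four-membered ring. That is more secure than the bromination and inversion used here, and the plan chosen must accept that. The weak points are numerous. C7 is sp2 in A1, so the carvone stereocentre cannot be used, and C10, C5 and C6 would have to be made by asymmetric synthesis. After the photoreaction the route still needs ozonolysis, a Baeyer–Villiger insertion in which the migrating carbon C8 is deactivated by the adjacent C9 carbonyl, α-methylenation, and unmasking of both the vinyl and the C5 arm. The chosen plan carries all three alkenes in their final form from step 7 and uses a chiral-pool ring.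

**Alternative 2:** This road cuts the ring bond C7–C8 together with the O8–C12 ester bond. The precursor is the open-chain aldehyde A4, carrying a Z-2-(bromomethyl)enoate. Zinc or indium gives an allylmetal that adds through C7 to the C8 aldehyde, and the alkoxide lactonises, giving A5 with all six stereocentres and the methylene lactone in one step. In convergence of the end game it is better than the chosen plan: A5 needs only two desilylations, an acylation and an oxidation, with no hydride reduction at C9 and no late allylic oxidation. Against this, A4 holds four contiguous stereocentres, one of them the quaternary C10, and has to be built by acyclic asymmetric synthesis. Its α-silyloxy aldehyde is epimerisable. The cyclisation must also set C7 and C8 correctly relative to C6 and C9 through a transition state whose preference is not obvious. The chosen plan offers a commercial ring that fixes C7 from the start and a relay in which each new centre is set by its neighbour.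

**Alternative 3:** This road cuts C6–C7. SmI2 reduces the C6 aldehyde of the butenolide A6 to a ketyl that adds to C7, closing the carbocycle cis-fused to the existing lactone and giving hydroxy lactone A7. The merit is that O8 and O9 are in place before the ring forms, so neither the bromide inversion nor the C9 reduction of the chosen plan is needed, and the free 6-hydroxyl is ready for acetylation. The weak points are an acyclic precursor with four stereocentres including C10, an α-branched aldehyde that can epimerise, and an uncertain carbinol configuration at C6. The saturated lactone would also have to be α-methylenated late, next to base-sensitive groups. The chosen plan is shorter to its key intermediate and carries C11=C13 from carvone.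

Key step: step 7

## Route

Step 1
Reactants: 1 (R)-(−)-carvone
Product: 2 (5R)-5-(3-chloroprop-1-en-2-yl)-2-methylcyclohex-2-en-1-one
Conditions: Ca(OCl)2, CO2 (dry ice), CH2Cl2/H2O, 0 °C
Reagents that add atoms: calcium hypochlorite, [Ca+2].[O-]Cl.[O-]Cl
Why: Ene-type allylic chlorination by hypochlorous acid attacks only the electron-rich 1,1-disubstituted alkene and leaves the enone untouched; the stereocentre is not involved.

Step 2
Reactants: 2 (5R)-5-(3-chloroprop-1-en-2-yl)-2-methylcyclohex-2-en-1-one
Product: 3 (5R)-5-(3-acetoxyprop-1-en-2-yl)-2-methylcyclohex-2-en-1-one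
Conditions: KOAc, Bu4NI (cat.), DMF, 60 °C
Reagents that add atoms: potassium acetate, CC(=O)[O-].[K+]
Why: SN2 displacement of a primary allylic chloride by acetate with iodide catalysis (Finkelstein activation).

Step 3
Reactants: 3 (5R)-5-(3-acetoxyprop-1-en-2-yl)-2-methylcyclohex-2-en-1-one
Product: 4 (5R)-5-(3-hydroxyprop-1-en-2-yl)-2-methylcyclohex-2-en-1-one
Conditions: K2CO3 (cat.), MeOH, 0 °C
Reagents that add atoms: none
Why: Base-catalysed transesterification removes the acetate; the enone tolerates catalytic carbonate in cold methanol.

Step 4
Reactants: 4 (5R)-5-(3-hydroxyprop-1-en-2-yl)-2-methylcyclohex-2-en-1-one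
Product: 5 (5R)-5-[3-(tert-butyldimethylsilyloxy)prop-1-en-2-yl]-2-methylcyclohex-2-en-1-one
Conditions: TBSCl, imidazole, CH2Cl2, 0 °C → rt
Reagents that add atoms: tert-butyldimethylsilyl chloride, CC(C)(C)[Si](C)(C)Cl
Why: Standard silylation of a primary allylic alcohol; the ether masks O12 against the Grignard reagent and prevents a second, competing alkoxide in step 7.

Step 5
Reactants: 5 (5R)-5-[3-(tert-butyldimethylsilyloxy)prop-1-en-2-yl]-2-methylcyclohex-2-en-1-one
Product: 6 (5S)-1-(tert-butyldimethylsilyloxy)-5-[3-(tert-butyldimethylsilyloxy)prop-1-en-2-yl]-2-methylcyclohexa-1,3-diene (linear dienol ether C9=C10–C5=C6)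
Conditions: KOt-Bu, THF, 0 °C; then TBSCl, −78 °C → rt
Reagents that add atoms: tert-butyldimethylsilyl chloride, CC(C)(C)[Si](C)(C)Cl
Why: Under equilibrating alkoxide conditions the enone should give the extended (γ-deprotonated) dienolate, which is more stable than the cross-conjugated one, and O-silylation traps it as the linear dienol ether. C7 is not acidic, so the stereocentre is untouched (the descriptor changes only because the priorities change).

Step 6
Reactants: 6 linear dienol silyl ether
Product: 7 (4S,5R)-4-hydroxy-5-[3-(tert-butyldimethylsilyloxy)prop-1-en-2-yl]-2-methylcyclohex-2-en-1-one (O6 upper, C7 arm lower)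
Conditions: mCPBA, NaHCO3, CH2Cl2, −20 °C; aq. Na2S2O3/NaHCO3
Reagents that add atoms: 3-chloroperoxybenzoic acid, OOC(=O)c1cccc(Cl)c1
Why: Vinylogous Rubottom oxidation: the peracid epoxidises the distal C5=C6 bond of the electron-rich diene much faster than the isolated alkene, and the epoxide opens to the γ-hydroxy enone with loss of silicon. The oxidant should approach anti to the adjacent C7 arm, which sets C6 trans to it.

Step 7
Reactants: 7 γ-hydroxy enone; 8 isopropenylmagnesium bromide; 9 vinyl bromide
Product: 12 4-hydroxy-2-methyl-3-(prop-1-en-2-yl)-5-[3-(tert-butyldimethylsilyloxy)prop-1-en-2-yl]-2-vinylcyclohexan-1-one (ring positions 1–5 = C9, C10, C5, C6, C7; C14, isopropenyl and O6 upper; vinyl and C7 arm lower), via bromomagnesium alkoxide 10 (not isolated), via bromomagnesium enolate 11 (not isolated)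
Conditions: 8 (3 equiv), THF, −78 → −20 °C; then Pd2(dba)3 (2.5 mol %), XPhos (10 mol %), 9 (5 equiv, THF solution), sealed vessel, 0 → 45 °C; aq. NH4Cl
Reagents that add atoms: none
Why: The first equivalent of 8 deprotonates O6 to give alkoxide 10, and a second equivalent bound to that alkoxide is delivered to C5 through a five-membered cyclic transition state, the known alkoxide-directed conjugate addition of Grignard reagents to γ-hydroxy enones; this forms C5–C4 and enolate 11. C5 is therefore set syn to O6, and this is also the axial trajectory anti to the equatorial C7 arm, so delivery and substrate bias agree; the intramolecular delivery is what favours 1,4- over 1,2-addition. Vinyl bromide 9 adds oxidatively to zerovalent palladium, the C9–C10 magnesium enolate transmetalates to the resulting vinyl complex of divalent palladium, and reductive elimination forms C10–C1, as in the palladium-catalysed α-vinylation of ketone enolates that is known to build quaternary carbons. The enolate is regiodefined by the conjugate addition, so coupling occurs at C10 and not at C8. The new bond forms on the face anti to the freshly installed C5 isopropenyl group, which puts the vinyl group on the lower face and C14 on the upper face. No ring closes. The step needs C- over O-coupling and no proton transfer to C8; the bulky biarylphosphine accelerates C–C reductive elimination, the magnesium enolate is only weakly basic, and surplus 8 is removed by Kumada coupling with excess 9 to volatile isoprene.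

Step 8
Reactants: 12 hydroxy ketone
Product: 13 O6-acetate of 12
Conditions: Ac2O, DMAP (cat.), pyridine, CH2Cl2, 0 °C → rt
Reagents that add atoms: acetic anhydride, CC(=O)OC(C)=O
Why: Standard acylation of the only free hydroxyl; the acetate of the target doubles as the protecting group for O6 and has no elimination pathway (it is γ to the ketone).

Step 9
Reactants: 13 keto acetate
Product: 14 trimethylsilyl enol ether of 13 (C8=C9)
Conditions: TMSOTf, Et3N, CH2Cl2, −78 → 0 °C
Reagents that add atoms: trimethylsilyl trifluoromethanesulfonate, C[Si](C)(C)OS(=O)(=O)C(F)(F)F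
Why: Soft enolisation silylates the ketone far faster than the acetate, and only C8 carries α-hydrogens, so a single enol ether can form.

Step 10
Reactants: 14 silyl enol ether
Product: 15 8-bromo ketone (Br upper, trans to the C7 arm)
Conditions: NBS, NaHCO3, THF, −78 °C
Reagents that add atoms: N-bromosuccinimide, O=C1CCC(=O)N1Br
Why: Electrophilic bromination of a silyl enol ether is much faster than attack on the unactivated alkenes. Bromine should enter C8 from the upper face, anti to the C7 arm and to the lower-face vinyl group on C10, and the trans bromide is also the more stable epimer.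

Step 11
Reactants: 15 bromo ketone silyl ether
Product: 16 primary allylic alcohol (C12–OH)
Conditions: HF (48 % aq.), MeCN, 0 °C
Reagents that add atoms: none
Why: Acidic fluoride cleaves the primary silyl ether; avoiding basic or nucleophilic conditions keeps the α-bromo ketone and the acetate intact.

Step 12
Reactants: 16 allylic alcohol
Product: 17 C12 aldehyde (2-substituted acrolein on C7)
Conditions: MnO2, CH2Cl2, rt
Reagents that add atoms: none
Why: MnO2 oxidises allylic alcohols selectively under neutral heterogeneous conditions.

Step 13
Reactants: 17 aldehyde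
Product: 18 C12 carboxylic acid (8-bromo-9-oxo acid)
Conditions: NaClO2, NaH2PO4, 2-methyl-2-butene, t-BuOH/H2O, 0 °C → rt
Reagents that add atoms: sodium chlorite, [Na+].[O-]Cl=O
Why: Pinnick oxidation converts the enal to the acrylic acid at buffered pH; the scavenger protects the isopropenyl and vinyl groups from hypochlorous acid.

Step 14
Reactants: 18 bromo acid
Product: 19 keto lactone (cis-fused 8,12-olide, C9 ketone, O6 acetate)
Conditions: KHCO3, DMF, rt
Reagents that add atoms: none
Why: Intramolecular SN2 displacement (5-exo-tet) of the activated α-bromo ketone by the carboxylate inverts C8, so O8 arrives on the lower face and the lactone is necessarily cis-fused to the C7 arm. Br and H7 are syn, which disfavours E2 elimination.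

Step 15
Reactants: 19 keto lactone
Product: 20 9-hydroxy lactone (O9 lower, cis to O8)
Conditions: NaBH4, CeCl3·7H2O, MeOH, −78 °C
Reagents that add atoms: none
Why: Luche reduction: hydride is expected on the upper face, anti to the axial C8–O bond (polar Felkin–Anh) and on the convex face of the cis-fused bicycle, giving the equatorial lower-face alcohol. The 1,2-selective cerium conditions at low temperature should leave the methylene lactone and the acetate untouched.

Step 16
Reactants: 20 hydroxy lactone; 21 angelic acid [(Z)-2-methylbut-2-enoic acid]
Product: 23 9-O-angelate, via mixed anhydride 22 (not isolated)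
Conditions: 21, 2,4,6-trichlorobenzoyl chloride, Et3N, toluene, rt; then 20, 75 °C
Reagents that add atoms: none
Why: Yamaguchi-type esterification: the alcohol attacks the unhindered angeloyl carbonyl of 22 because the aroyl carbonyl is shielded by two ortho chlorines. Working without a nucleophilic catalyst is the established way to keep the Z geometry.

Step 17
Reactants: 23 angelate
Product: 24 C3 allylic alcohol (C5 arm = 3-hydroxyprop-1-en-2-yl)
Conditions: SeO2 (0.5 equiv), t-BuOOH, CH2Cl2, 0 °C → rt
Reagents that add atoms: selenium dioxide, O=[Se]=O; tert-butyl hydroperoxide (terminal oxidant), CC(C)(C)OO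
Why: Allylic oxidation by ene reaction and [2,3]-shift at the only electron-rich alkene bearing allylic hydrogens; the methyl reacts in preference to the hindered tertiary C5–H. Any enal formed directly converges in step 18.

Step 18
Reactants: 24 allylic alcohol
Product: 25 target
Conditions: MnO2, CH2Cl2, rt
Reagents that add atoms: none
Why: Selective neutral oxidation of the primary allylic alcohol to the enal; esters, lactone and the other alkenes are inert.

## Compound list

1 | (R)-(−)-carvone | CC1=CC[C@@H](C(C)=C)CC1=O | starting material
2 | (5R)-5-(3-chloroprop-1-en-2-yl)-2-methylcyclohex-2-en-1-one | CC1=CC[C@@H](C(=C)CCl)CC1=O | intermediate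
3 | (5R)-5-(3-acetoxyprop-1-en-2-yl)-2-methylcyclohex-2-en-1-one | CC1=CC[C@@H](C(=C)COC(C)=O)CC1=O | intermediate
4 | (5R)-5-(3-hydroxyprop-1-en-2-yl)-2-methylcyclohex-2-en-1-one | CC1=CC[C@@H](C(=C)CO)CC1=O | intermediate
5 | (5R)-5-[3-(tert-butyldimethylsilyloxy)prop-1-en-2-yl]-2-methylcyclohex-2-en-1-one | CC1=CC[C@@H](C(=C)CO[Si](C)(C)C(C)(C)C)CC1=O | intermediate
6 | (5S)-1-(tert-butyldimethylsilyloxy)-5-[3-(tert-butyldimethylsilyloxy)prop-1-en-2-yl]-2-methylcyclohexa-1,3-diene | CC1=C(O[Si](C)(C)C(C)(C)C)C[C@H](C(=C)CO[Si](C)(C)C(C)(C)C)C=C1 | intermediate
7 | (4S,5R)-4-hydroxy-5-[3-(tert-butyldimethylsilyloxy)prop-1-en-2-yl]-2-methylcyclohex-2-en-1-one | CC1=C[C@H](O)[C@@H](C(=C)CO[Si](C)(C)C(C)(C)C)CC1=O | intermediate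
8 | isopropenylmagnesium bromide | CC(=C)[Mg]Br | starting material
9 | vinyl bromide | C=CBr | starting material
10 | bromomagnesium O6-alkoxide of 7 | CC1=C[C@H](O[Mg]Br)[C@@H](C(=C)CO[Si](C)(C)C(C)(C)C)CC1=O | intermediate
11 | bis(bromomagnesium) C9-enolate O6-alkoxide, isopropenyl on C5 (upper) | CC1=C(O[Mg]Br)C[C@H](C(=C)CO[Si](C)(C)C(C)(C)C)[C@@H](O[Mg]Br)[C@H]1C(C)=C | intermediate
12 | 4-hydroxy-2-methyl-3-(prop-1-en-2-yl)-5-[3-(tert-butyldimethylsilyloxy)prop-1-en-2-yl]-2-vinylcyclohexan-1-one (C14, isopropenyl, O6 upper; vinyl, C7 arm lower) | C=C[C@]1(C)C(=O)C[C@H](C(=C)CO[Si](C)(C)C(C)(C)C)[C@@H](O)[C@H]1C(C)=C | intermediate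
13 | O6-acetate of 12 | C=C[C@]1(C)C(=O)C[C@H](C(=C)CO[Si](C)(C)C(C)(C)C)[C@@H](OC(C)=O)[C@H]1C(C)=C | intermediate
14 | C8=C9 trimethylsilyl enol ether of 13 | C=C[C@]1(C)C(O[Si](C)(C)C)=C[C@H](C(=C)CO[Si](C)(C)C(C)(C)C)[C@@H](OC(C)=O)[C@H]1C(C)=C | intermediate
15 | 8-bromo ketone (Br upper), O6 acetate, O12 silyl ether | C=C[C@]1(C)C(=O)[C@@H](Br)[C@H](C(=C)CO[Si](C)(C)C(C)(C)C)[C@@H](OC(C)=O)[C@H]1C(C)=C | intermediate
16 | 8-bromo ketone with free C12 hydroxyl | C=C[C@]1(C)C(=O)[C@@H](Br)[C@H](C(=C)CO)[C@@H](OC(C)=O)[C@H]1C(C)=C | intermediate
17 | 8-bromo ketone C12 aldehyde | C=C[C@]1(C)C(=O)[C@@H](Br)[C@H](C(=C)C=O)[C@@H](OC(C)=O)[C@H]1C(C)=C | intermediate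
18 | 8-bromo ketone C12 carboxylic acid | C=C[C@]1(C)C(=O)[C@@H](Br)[C@H](C(=C)C(=O)O)[C@@H](OC(C)=O)[C@H]1C(C)=C | intermediate
19 | cis-fused 8,12-olide, C9 ketone, O6 acetate, C5 isopropenyl | C=C[C@]1(C)C(=O)[C@@H]2OC(=O)C(=C)[C@@H]2[C@@H](OC(C)=O)[C@H]1C(C)=C | intermediate
20 | 9-hydroxy lactone (O9 lower) | C=C[C@]1(C)[C@H](O)[C@@H]2OC(=O)C(=C)[C@@H]2[C@@H](OC(C)=O)[C@H]1C(C)=C | intermediate
21 | angelic acid, (Z)-2-methylbut-2-enoic acid | C/C=C(/C)C(=O)O | starting material
22 | angelic 2,4,6-trichlorobenzoic anhydride | C/C=C(/C)C(=O)OC(=O)c1c(Cl)cc(Cl)cc1Cl | intermediate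
23 | 9-O-angelate of 20 | C=C[C@]1(C)[C@H](OC(=O)/C(C)=C\C)[C@@H]2OC(=O)C(=C)[C@@H]2[C@@H](OC(C)=O)[C@H]1C(C)=C | intermediate
24 | C3 allylic alcohol of 23 | C=C[C@]1(C)[C@H](OC(=O)/C(C)=C\C)[C@@H]2OC(=O)C(=C)[C@@H]2[C@@H](OC(C)=O)[C@H]1C(=C)CO | intermediate
25 | CNP0252310.2 | C=C[C@]1(C)[C@H](OC(=O)/C(C)=C\C)[C@@H]2OC(=O)C(=C)[C@@H]2[C@@H](OC(C)=O)[C@H]1C(=C)C=O | target

## Step count and least certain steps

Total: 18 steps. Longest linear sequence: 18 steps (1 → 25); 8, 9 and 21 enter as purchased reagents.

**Step 7 (key step).** Two things are most likely to go wrong. The Grignard reagent may add 1,2 if delivery from the O6 alkoxide is slow. The aggregated magnesium enolate may also transmetalate sluggishly, so that simple protonation, proton transfer to C8 or O-vinylation compete. Fallback: from 7 the directed conjugate addition is run alone and enolate 11 is captured by Michael addition to phenyl vinyl sulfoxide, a vinyl cation equivalent, to give the 2-(phenylsulfinyl)ethyl ketone F1. Thermal sulfoxide syn-elimination (toluene, 110 °C, NaHCO3) then gives the vinyl group and the route rejoins at 12.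

**Step 5.** Deprotonation at C8 may persist, giving the cross-conjugated dienol ether, or the dienolate may undergo Michael self-condensation under the equilibrating base. Fallback: from 5 the linear dienol is made under acid-catalysed thermodynamic conditions as the dienyl acetate F2 (isopropenyl acetate, TsOH cat.). Buffered mCPBA oxidation of F2 gives the γ-hydroxy enone directly, rejoining at 7.

**Step 6.** The peracid may epoxidise the more substituted C9=C10 enol ether bond, leading to hydroxylation at C10, and facial selectivity at C6 may be poor. Fallback: from 6, [4+2] cycloaddition of singlet oxygen (O2, hν, tetraphenylporphyrin, CH2Cl2, −78 °C) can only join C9 and C6 and gives the endoperoxide F3 anti to the C7 arm. Reduction with thiourea in methanol collapses it to 7.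

**Step 15.** Hydride may be delivered from the lower face if the ring adopts the conformer with equatorial O8, and the methylene lactone may suffer conjugate reduction. Fallback: from 19 the substrate-controlled reduction is replaced by a catalyst-controlled Corey–Bakshi–Shibata reduction. The enantiomer of 2-methyl-CBS-oxazaborolidine is chosen to deliver hydride to the upper face, with catecholborane as reductant so that the alkenes are not hydroborated. The route rejoins at 20 and no new compound is made.

**Step 16.** Acylation of the hindered C9 hydroxyl next to quaternary C10 may be slow, and the angelate may isomerise to the tiglate at the temperature needed. Fallback: from 20 the alcohol is acylated with the less hindered 2-[bis(2,2,2-trifluoroethoxy)phosphoryl]propanoic acid (carbodiimide coupling) to give the phosphonate ester F4. A Still–Gennari olefination with acetaldehyde (KN(SiMe3)2, 18-crown-6, THF, −78 °C) then builds the Z-enoate on the molecule and rejoins at 23.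

**Step 17.** Hydrogen abstraction at the tertiary C5–H may compete, the hindered alkene may react slowly, and over-oxidation is possible. Fallback: from 23 a Schenck ene reaction with singlet oxygen (O2, hν, tetraphenylporphyrin, CH2Cl2) gives the primary allylic hydroperoxide F5. The electron-poor alkenes and the vinyl group are inert to singlet oxygen. Dehydration of F5 with Ac2O/pyridine gives the enal directly, rejoining at 25.

## Further compounds

F1 | step 7 | 2-[2-(phenylsulfinyl)ethyl] analogue of 12 (sulfinylethyl in place of vinyl on C10) | O=S(CC[C@]1(C)C(=O)C[C@H](C(=C)CO[Si](C)(C)C(C)(C)C)[C@@H](O)[C@H]1C(C)=C)c1ccccc1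
F2 | step 5 | (5S)-1-acetoxy-5-[3-(tert-butyldimethylsilyloxy)prop-1-en-2-yl]-2-methylcyclohexa-1,3-diene | CC1=C(OC(C)=O)C[C@H](C(=C)CO[Si](C)(C)C(C)(C)C)C=C1
F3 | step 6 | C9,C6-endoperoxide of 6 (peroxide bridge upper, silyloxy at bridgehead C9) | CC1=C[C@@H]2OO[C@@]1(O[Si](C)(C)C(C)(C)C)C[C@@H]2C(=C)CO[Si](C)(C)C(C)(C)C
F0 | step 15 | none | none
F4 | step 16 | 9-O-{2-[bis(2,2,2-trifluoroethoxy)phosphoryl]propanoate} of 20 | C=C[C@]1(C)[C@H](OC(=O)C(C)P(=O)(OCC(F)(F)F)OCC(F)(F)F)[C@@H]2OC(=O)C(=C)[C@@H]2[C@@H](OC(C)=O)[C@H]1C(C)=C
F5 | step 17 | C3 allylic hydroperoxide of 23 | C=C[C@]1(C)[C@H](OC(=O)/C(C)=C\C)[C@@H]2OC(=O)C(=C)[C@@H]2[C@@H](OC(C)=O)[C@H]1C(=C)COO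
A1 | alternative 1 | C9 enone (C7=C8) with O6 silyl ether, C5 2-methyl-1,3-dioxolan-2-yl and C10 methyl/2-silyloxyethyl | CC(C)(C)[Si](C)(C)OCC[C@]1(C)C(=O)C=C[C@@H](O[Si](C)(C)C(C)(C)C)[C@H]1C2(C)OCCO2
A2 | alternative 1 | allene (propadiene) | C=C=C
A3 | alternative 1 | cis-fused methylenecyclobutane photoadduct | CC(C)(C)[Si](C)(C)OCC[C@]1(C)C(=O)[C@@H]2C(=C)C[C@@H]2[C@@H](O[Si](C)(C)C(C)(C)C)[C@H]1C3(C)OCCO3
A4 | alternative 2 | open-chain C8 aldehyde with Z-2-(bromomethyl)enoate (C7=C11), O9 triethylsilyl ether, O6 acetate | O=C[C@@H](O[Si](CC)(CC)CC)[C@@](C)(C=C)[C@H](C(=C)CO[Si](C)(C)C(C)(C)C)[C@H](OC(C)=O)/C=C(\CBr)C(=O)OC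
A5 | alternative 2 | bicyclic cis-fused α-methylene lactone with all six ring stereocentres | C=C[C@]1(C)[C@H](O[Si](CC)(CC)CC)[C@@H]2OC(=O)C(=C)[C@@H]2[C@@H](OC(C)=O)[C@H]1C(=C)CO[Si](C)(C)C(C)(C)C
A6 | alternative 3 | C6 aldehyde tethered to the C8 butenolide (C7=C11), O9 silyl ether | O=C[C@@H](C(=C)CO[Si](C)(C)C(C)(C)C)[C@](C)(C=C)[C@H](O[Si](C)(C)C(C)(C)C)[C@@H]1OC(=O)C=C1
A7 | alternative 3 | cis-fused 6-hydroxy lactone with saturated C11 | C=C[C@]1(C)[C@H](O[Si](C)(C)C(C)(C)C)[C@@H]2OC(=O)C[C@@H]2[C@@H](O)[C@H]1C(=C)CO[Si](C)(C)C(C)(C)C
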